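**Retrosynthetic overview** (flavanone numbering: O1, C2, C3, C4, C4a, C5–C8, C8a; ring B primed)

1. Target 31 ⇐ acid removal of all protecting groups from 30 ⇐ olefin cross-metathesis (allyl → prenyl) on flavanone 29.
2. Ring C of 29 (O1–C2–C3–C4–C4a–C8a) ⇐ two-atom ring expansion of the oxetan-2-one ring of (S)-β-lactone 27 (O1–C2–C3–C4) by insertion of the aryne carbons C4a≡C8a of 28 into its acyl C4–O1 bond. Enabling feature: O1–C2–C3–C4(=O) of ring C is a β-oxy-carbonyl unit, i.e. a β-lactone; O1 and C4 sit on adjacent ring-A carbons (an aryne); and the C5 oxygen next to C4a polarises that aryne so that O1 adds at C8a.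
3. Aryne precursor 23 ⇐ phloroglucinol 13 by two carbamate-directed ortho-metalations (SiMe3 at C4a, I at C8) and Negishi coupling at C8 with alkyl iodide 12.
4. 12 ⇐ Evans allylation of the acid from (R)-β-methyl-γ-butyrolactone 1; 27 ⇐ catalytic asymmetric ketene–aldehyde [2+2] on Boc-protected aldehyde 25.
5. Ring order: rings A and B are bought as arenes; the four-membered lactone ring is made in step 14 and becomes ring C in step 15; no other ring is formed.

Key step: step 15

Remark: (R)-4-methyldihydrofuran-2(3H)-one (1) is assumed to be purchased in enantiopure form.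

**Route**

Step 1
Reactants: 1 (R)-4-methyldihydrofuran-2(3H)-one
Product: 4 (R)-4-[(tert-butyldimethylsilyl)oxy]-3-methylbutanoic acid, via potassium 4-hydroxy-3-methylbutanoate 2 (not isolated), via bis-TBS ester ether 3 (not isolated)
Conditions: KOH, MeOH/H2O, rt, evaporate; TBSCl (2.5 equiv), imidazole, DMF, rt; K2CO3, MeOH/THF/H2O, 0 °C; AcOH to pH 5
Reagents that add atoms: potassium hydroxide [K+].[OH-]; tert-butyldimethylsilyl chloride CC(C)(C)[Si](C)(C)Cl
Why: Lactone saponification, exhaustive silylation and selective hydrolysis of the labile silyl ester should trap the γ-hydroxy acid in open form without touching the methyl-bearing stereocentre.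

Step 2
Reactants: 4 (R)-4-[(tert-butyldimethylsilyl)oxy]-3-methylbutanoic acid; 5 (S)-4-benzyloxazolidin-2-one
Product: 7 (S)-4-benzyl-3-[(R)-4-[(tert-butyldimethylsilyl)oxy]-3-methylbutanoyl]oxazolidin-2-one, via pivalic mixed anhydride 6 (not isolated)
Conditions: PivCl, Et3N, THF, −20 °C; then 5, LiCl, −20 °C → rt
Reagents that add atoms: none
Why: N-Acylation of the Evans oxazolidinone through the pivalic mixed anhydride (LiCl/Et3N variant) should install the auxiliary under conditions that leave the β-stereocentre and the silyl ether intact.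

Step 3
Reactants: 7 (S)-4-benzyl-3-[(R)-4-[(tert-butyldimethylsilyl)oxy]-3-methylbutanoyl]oxazolidin-2-one; 8 allyl iodide
Product: 10 (S)-4-benzyl-3-[(2S,3R)-2-allyl-4-[(tert-butyldimethylsilyl)oxy]-3-methylbutanoyl]oxazolidin-2-one, via sodium Z-enolate 9 (not isolated)
Conditions: NaHMDS, THF, −78 °C; 8, −78 → −45 °C
Reagents that add atoms: none
Why: Evans asymmetric alkylation, in which the chelated sodium (Z)-enolate should be allylated on the face opposite the benzyl group of the (S)-auxiliary and so set the (2S) centre next to the existing (3R) centre under auxiliary control; allyl stands in for prenyl because a tethered trisubstituted olefin with allylic hydrogens would later trap the aryne in an intramolecular ene reaction.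

Step 4
Reactants: 10 (S)-4-benzyl-3-[(2S,3R)-2-allyl-4-[(tert-butyldimethylsilyl)oxy]-3-methylbutanoyl]oxazolidin-2-one
Product: 11 (2S,3R)-2-allyl-4-[(tert-butyldimethylsilyl)oxy]-3-methylbutan-1-ol
Conditions: LiBH4, MeOH (1 equiv), THF, 0 °C
Reagents that add atoms: none
Why: Reductive cleavage of the N-acyl oxazolidinone with LiBH4 should give the primary alcohol without epimerising the α-centre and return the auxiliary.

Step 5
Reactants: 11 (2S,3R)-2-allyl-4-[(tert-butyldimethylsilyl)oxy]-3-methylbutan-1-ol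
Product: 12 tert-butyl{[(2R,3S)-3-(iodomethyl)-2-methylhex-5-en-1-yl]oxy}dimethylsilane
Conditions: I2, PPh3, imidazole, CH2Cl2, 0 °C → rt
Reagents that add atoms: iodine II
Why: Appel-type iodination of the primary alcohol should proceed at a carbon that is not a stereocentre and leave the silyl ether and olefin untouched.

Step 6
Reactants: 13 phloroglucinol
Product: 14 3,5-bis(methoxymethoxy)phenol
Conditions: MOMCl (2.0 equiv), iPr2NEt, DMF, 0 °C → rt
Reagents that add atoms: chloromethyl methyl ether COCCl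
Why: Williamson-type O-alkylation with two equivalents of MOMCl should give the bis-ether as the main product of a statistical protection, to be separated from mono- and tris-ethers by chromatography.

Step 7
Reactants: 14 3,5-bis(methoxymethoxy)phenol
Product: 15 3,5-bis(methoxymethoxy)phenyl N,N-diethylcarbamate
Conditions: Et2NCOCl, K2CO3, MeCN, reflux
Reagents that add atoms: N,N-diethylcarbamoyl chloride CCN(CC)C(Cl)=O
Why: O-Carbamoylation of the phenol should install the strongest oxygen-based directing group for the two ortho-metalations that follow.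

Step 8
Reactants: 15 3,5-bis(methoxymethoxy)phenyl N,N-diethylcarbamate
Product: 17 3,5-bis(methoxymethoxy)-2-(trimethylsilyl)phenyl N,N-diethylcarbamate, via aryllithium 16 (not isolated)
Conditions: s-BuLi, TMEDA, THF, −78 °C; TMSCl, −78 °C
Reagents that add atoms: chlorotrimethylsilane C[Si](C)(C)Cl
Why: Directed ortho-metalation, in which the carbamate and the flanking OMOM group should direct lithiation to one of the two equivalent positions between them, with silylation at −78 °C before anionic Fries rearrangement can set in.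

Step 9
Reactants: 17 3,5-bis(methoxymethoxy)-2-(trimethylsilyl)phenyl N,N-diethylcarbamate
Product: 19 2-iodo-3,5-bis(methoxymethoxy)-6-(trimethylsilyl)phenyl N,N-diethylcarbamate, via aryllithium 18 (not isolated)
Conditions: s-BuLi, TMEDA, THF, −78 °C; I2, −78 °C
Reagents that add atoms: iodine II
Why: A second directed ortho-metalation at the only remaining position flanked by the carbamate and an OMOM group, followed by iodine quench, should place the coupling handle at the future C8.

Step 10
Reactants: 12 tert-butyl{[(2R,3S)-3-(iodomethyl)-2-methylhex-5-en-1-yl]oxy}dimethylsilane; 19 2-iodo-3,5-bis(methoxymethoxy)-6-(trimethylsilyl)phenyl N,N-diethylcarbamate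
Product: 21 2-[(2R,3R)-2-allyl-4-[(tert-butyldimethylsilyl)oxy]-3-methylbutyl]-3,5-bis(methoxymethoxy)-6-(trimethylsilyl)phenyl N,N-diethylcarbamate, via alkylzinc iodide 20 (not isolated)
Conditions: 12, Zn dust (cat. TMSCl/BrCH2CH2Br), LiCl, THF, 40 °C; then 19, Pd(OAc)2 (3 mol%), SPhos (6 mol%), THF/NMP, 50 °C
Reagents that add atoms: none
Why: Negishi sp3–sp2 cross-coupling of the primary alkylzinc with the di-ortho-substituted aryl iodide should form the C8–CH2 bond without affecting the two stereocentres, which are β and γ to the metal.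

Step 11
Reactants: 21 2-[(2R,3R)-2-allyl-4-[(tert-butyldimethylsilyl)oxy]-3-methylbutyl]-3,5-bis(methoxymethoxy)-6-(trimethylsilyl)phenyl N,N-diethylcarbamate
Product: 22 2-[(2R,3R)-2-allyl-4-[(tert-butyldimethylsilyl)oxy]-3-methylbutyl]-3,5-bis(methoxymethoxy)-6-(trimethylsilyl)phenol
Conditions: LiAlH4, THF, 0 °C → reflux
Reagents that add atoms: none
Why: Reductive cleavage of the aryl carbamate with LiAlH4 should free the phenol while the aryl silane, the silyl and MOM ethers and the terminal olefin are inert to hydride.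

Step 12
Reactants: 22 2-[(2R,3R)-2-allyl-4-[(tert-butyldimethylsilyl)oxy]-3-methylbutyl]-3,5-bis(methoxymethoxy)-6-(trimethylsilyl)phenol
Product: 23 2-[(2R,3R)-2-allyl-4-[(tert-butyldimethylsilyl)oxy]-3-methylbutyl]-3,5-bis(methoxymethoxy)-6-(trimethylsilyl)phenyl trifluoromethanesulfonate
Conditions: Tf2O, pyridine, CH2Cl2, −20 → 0 °C
Reagents that add atoms: trifluoromethanesulfonic anhydride O=S(=O)(OS(=O)(=O)C(F)(F)F)C(F)(F)F
Why: O-Triflation of the phenol should complete the 2-(trimethylsilyl)aryl triflate needed for fluoride-induced aryne generation.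

Step 13
Reactants: 24 4-hydroxy-2-methoxybenzaldehyde
Product: 25 tert-butyl (4-formyl-3-methoxyphenyl) carbonate
Conditions: Boc2O, DMAP (5 mol%), MeCN, rt
Reagents that add atoms: di-tert-butyl dicarbonate CC(C)(C)OC(=O)OC(=O)OC(C)(C)C
Why: DMAP-catalysed O-acylation should give the aryl tert-butyl carbonate, which weakens the donor strength of the para oxygen (stabilising the later benzylic β-lactone) and is removable by acid.

Step 14
Reactants: 25 tert-butyl (4-formyl-3-methoxyphenyl) carbonate
Product: 27 tert-butyl {3-methoxy-4-[(2S)-4-oxooxetan-2-yl]phenyl} carbonate, via ketene 26 (not isolated)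
Conditions: AcCl (2.5 equiv), iPr2NEt (2.5 equiv), O-TMS-quinidine (10 mol%), LiClO4 (1 equiv), CH2Cl2/Et2O, −78 °C; isolate cold and use at once
Reagents that add atoms: acetyl chloride CC(Cl)=O
Why: Catalytic asymmetric formal [2+2] cycloaddition of in situ ketene with the aldehyde under cinchona-alkaloid/lithium co-catalysis, in which the alkaloid-bound acetyl enolate adds to the Li-activated aldehyde and lactonises, the quinidine-derived catalyst being expected to give the (S)-lactone by analogy with related alkaloid-catalysed ketene–aldehyde cycloadditions (the quinine pseudo-enantiomer gives the antipode).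

Step 15
Reactants: 23 2-[(2R,3R)-2-allyl-4-[(tert-butyldimethylsilyl)oxy]-3-methylbutyl]-3,5-bis(methoxymethoxy)-6-(trimethylsilyl)phenyl trifluoromethanesulfonate; 27 tert-butyl {3-methoxy-4-[(2S)-4-oxooxetan-2-yl]phenyl} carbonate
Product: 29 tert-butyl {4-[(2S)-8-[(2R,3R)-2-allyl-4-[(tert-butyldimethylsilyl)oxy]-3-methylbutyl]-5,7-bis(methoxymethoxy)-4-oxo-3,4-dihydro-2H-chromen-2-yl]-3-methoxyphenyl} carbonate, via aryne 28 (not isolated)
Conditions: 27 (2.5 equiv), CsF (3 equiv), 18-crown-6 (cat.), toluene/MeCN 3:1, rt; 23 added over 6 h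
Reagents that add atoms: none
Why: Proposed new method: fluoride-induced 1,2-elimination of 23 should give aryne 28, the ring oxygen O1 of the β-lactone should add to aryne carbon C8a, the aryl anion so formed at C4a should attack the adjacent lactone carbonyl C4, and the bicyclic alkoxide should collapse with cleavage of the strained acyl C4–O1 bond, so that C4a and C8a end up inserted between C4 and O1. The closest known reaction types are the σ-insertion of arynes into the N–C(=O) bond of amides and β-lactams (giving 2,3-dihydroquinolin-4-ones) and the C–O insertion of arynes into carboxylic acids that leads to 2-hydroxyaryl ketones and chroman-4-ones. Ring C is closed by two-atom ring expansion of the oxetan-2-one (4-exo attack of C4a on C4, then fragmentation), not by cyclisation of an open chain. No new stereocentre is formed: C2 is the lactone β-carbon and its O1–C2 bond is never broken, so the (S) configuration should be carried over unchanged. The step needs regioselectivity (O1 to C8a, acyl to C4a), which the C5 OMOM group should secure by polarising the aryne so that the nucleophile adds to the distal carbon and the anion develops next to oxygen. It also needs attack through the ring oxygen without ionisation of the benzylic C2–O1 bond, which the reduced ester resonance of the strained lactone, the electron-poor carbonate on ring B, the low-polarity medium and the allyl (not prenyl) side chain are meant to secure.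

Step 16
Reactants: 29 tert-butyl {4-[(2S)-8-[(2R,3R)-2-allyl-4-[(tert-butyldimethylsilyl)oxy]-3-methylbutyl]-5,7-bis(methoxymethoxy)-4-oxo-3,4-dihydro-2H-chromen-2-yl]-3-methoxyphenyl} carbonate
Product: 30 tert-butyl {4-[(2S)-8-[(2R,3R)-4-[(tert-butyldimethylsilyl)oxy]-3-methyl-2-(3-methylbut-2-en-1-yl)butyl]-5,7-bis(methoxymethoxy)-4-oxo-3,4-dihydro-2H-chromen-2-yl]-3-methoxyphenyl} carbonate
Conditions: 2-methylbut-2-ene (excess), Grubbs II (5 mol%), CH2Cl2, 40 °C, sealed tube
Reagents that add atoms: 2-methylbut-2-ene CC=C(C)C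
Why: Olefin cross-metathesis of the terminal allyl group with excess 2-methylbut-2-ene should give the prenyl group under neutral conditions that do not endanger the base-sensitive flavanone stereocentre.

Step 17
Reactants: 30 tert-butyl {4-[(2S)-8-[(2R,3R)-4-[(tert-butyldimethylsilyl)oxy]-3-methyl-2-(3-methylbut-2-en-1-yl)butyl]-5,7-bis(methoxymethoxy)-4-oxo-3,4-dihydro-2H-chromen-2-yl]-3-methoxyphenyl} carbonate
Product: 31 (2S)-5,7-dihydroxy-2-(4-hydroxy-2-methoxyphenyl)-8-[(2R,3R)-4-hydroxy-3-methyl-2-(3-methylbut-2-en-1-yl)butyl]-2,3-dihydro-4H-chromen-4-one (CNP0081318.1)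
Conditions: 3 M aq. HCl/MeOH (1:5), 45 °C
Reagents that add atoms: none
Why: Acid-catalysed acetal exchange and solvolysis should remove both MOM ethers, the primary TBS ether and the aryl tert-butyl carbonate in one operation, acid being chosen because the C2 stereocentre of a flavanone epimerises under base by retro-oxa-Michael ring opening.

**Compound list**

1 | (R)-4-methyldihydrofuran-2(3H)-one | O=C1C[C@@H](C)CO1 | starting material
2 | potassium (R)-4-hydroxy-3-methylbutanoate | [K+].[O-]C(=O)C[C@@H](C)CO | intermediate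
3 | tert-butyldimethylsilyl (R)-4-[(tert-butyldimethylsilyl)oxy]-3-methylbutanoate | CC(C)(C)[Si](C)(C)OC(=O)C[C@@H](C)CO[Si](C)(C)C(C)(C)C | intermediate
4 | (R)-4-[(tert-butyldimethylsilyl)oxy]-3-methylbutanoic acid | OC(=O)C[C@@H](C)CO[Si](C)(C)C(C)(C)C | intermediate
5 | (S)-4-benzyloxazolidin-2-one | O=C1N[C@@H](Cc2ccccc2)CO1 | starting material
6 | (R)-4-[(tert-butyldimethylsilyl)oxy]-3-methylbutanoic pivalic anhydride | CC(C)(C)C(=O)OC(=O)C[C@@H](C)CO[Si](C)(C)C(C)(C)C | intermediate
7 | (S)-4-benzyl-3-[(R)-4-[(tert-butyldimethylsilyl)oxy]-3-methylbutanoyl]oxazolidin-2-one | O=C1OC[C@H](Cc2ccccc2)N1C(=O)C[C@@H](C)CO[Si](C)(C)C(C)(C)C | intermediate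
8 | allyl iodide (3-iodoprop-1-ene) | C=CCI | starting material
9 | sodium (Z)-enolate of 7 | [Na+].[O-]/C(=C\[C@@H](C)CO[Si](C)(C)C(C)(C)C)N1[C@@H](Cc2ccccc2)COC1=O | intermediate
10 | (S)-4-benzyl-3-[(2S,3R)-2-allyl-4-[(tert-butyldimethylsilyl)oxy]-3-methylbutanoyl]oxazolidin-2-one | O=C1OC[C@H](Cc2ccccc2)N1C(=O)[C@@H](CC=C)[C@@H](C)CO[Si](C)(C)C(C)(C)C | intermediate
11 | (2S,3R)-2-allyl-4-[(tert-butyldimethylsilyl)oxy]-3-methylbutan-1-ol | OC[C@@H](CC=C)[C@@H](C)CO[Si](C)(C)C(C)(C)C | intermediate
12 | tert-butyl{[(2R,3S)-3-(iodomethyl)-2-methylhex-5-en-1-yl]oxy}dimethylsilane | IC[C@@H](CC=C)[C@@H](C)CO[Si](C)(C)C(C)(C)C | intermediate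
13 | phloroglucinol (benzene-1,3,5-triol) | Oc1cc(O)cc(O)c1 | starting material
14 | 3,5-bis(methoxymethoxy)phenol | COCOc1cc(O)cc(OCOC)c1 | intermediate
15 | 3,5-bis(methoxymethoxy)phenyl N,N-diethylcarbamate | CCN(CC)C(=O)Oc1cc(OCOC)cc(OCOC)c1 | intermediate
16 | 2-lithio-3,5-bis(methoxymethoxy)phenyl N,N-diethylcarbamate | CCN(CC)C(=O)Oc1c([Li])c(OCOC)cc(OCOC)c1 | intermediate
17 | 3,5-bis(methoxymethoxy)-2-(trimethylsilyl)phenyl N,N-diethylcarbamate | CCN(CC)C(=O)Oc1c([Si](C)(C)C)c(OCOC)cc(OCOC)c1 | intermediate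
18 | 2-lithio-3,5-bis(methoxymethoxy)-6-(trimethylsilyl)phenyl N,N-diethylcarbamate | CCN(CC)C(=O)Oc1c([Si](C)(C)C)c(OCOC)cc(OCOC)c1[Li] | intermediate
19 | 2-iodo-3,5-bis(methoxymethoxy)-6-(trimethylsilyl)phenyl N,N-diethylcarbamate | CCN(CC)C(=O)Oc1c([Si](C)(C)C)c(OCOC)cc(OCOC)c1I | intermediate
20 | [(2S,3R)-2-allyl-4-[(tert-butyldimethylsilyl)oxy]-3-methylbutyl]zinc iodide | I[Zn]C[C@@H](CC=C)[C@@H](C)CO[Si](C)(C)C(C)(C)C | intermediate
21 | 2-[(2R,3R)-2-allyl-4-[(tert-butyldimethylsilyl)oxy]-3-methylbutyl]-3,5-bis(methoxymethoxy)-6-(trimethylsilyl)phenyl N,N-diethylcarbamate | CCN(CC)C(=O)Oc1c([Si](C)(C)C)c(OCOC)cc(OCOC)c1C[C@@H](CC=C)[C@@H](C)CO[Si](C)(C)C(C)(C)C | intermediate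
22 | 2-[(2R,3R)-2-allyl-4-[(tert-butyldimethylsilyl)oxy]-3-methylbutyl]-3,5-bis(methoxymethoxy)-6-(trimethylsilyl)phenol | Oc1c([Si](C)(C)C)c(OCOC)cc(OCOC)c1C[C@@H](CC=C)[C@@H](C)CO[Si](C)(C)C(C)(C)C | intermediate
23 | 2-[(2R,3R)-2-allyl-4-[(tert-butyldimethylsilyl)oxy]-3-methylbutyl]-3,5-bis(methoxymethoxy)-6-(trimethylsilyl)phenyl trifluoromethanesulfonate | O=S(=O)(Oc1c([Si](C)(C)C)c(OCOC)cc(OCOC)c1C[C@@H](CC=C)[C@@H](C)CO[Si](C)(C)C(C)(C)C)C(F)(F)F | intermediate
24 | 4-hydroxy-2-methoxybenzaldehyde | COc1cc(O)ccc1C=O | starting material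
25 | tert-butyl (4-formyl-3-methoxyphenyl) carbonate | COc1cc(OC(=O)OC(C)(C)C)ccc1C=O | intermediate
26 | ketene | C=C=O | intermediate
27 | tert-butyl {3-methoxy-4-[(2S)-4-oxooxetan-2-yl]phenyl} carbonate | COc1cc(OC(=O)OC(C)(C)C)ccc1[C@@H]1CC(=O)O1 | intermediate
28 | 3-[(2R,3R)-2-allyl-4-[(tert-butyldimethylsilyl)oxy]-3-methylbutyl]-4,6-bis(methoxymethoxy)-1,2-didehydrobenzene (aryne) | COCOC1=CC(OCOC)=C(C[C@@H](CC=C)[C@@H](C)CO[Si](C)(C)C(C)(C)C)C#C1 | intermediate
29 | tert-butyl {4-[(2S)-8-[(2R,3R)-2-allyl-4-[(tert-butyldimethylsilyl)oxy]-3-methylbutyl]-5,7-bis(methoxymethoxy)-4-oxo-3,4-dihydro-2H-chromen-2-yl]-3-methoxyphenyl} carbonate | COc1cc(OC(=O)OC(C)(C)C)ccc1[C@@H]1CC(=O)c2c(OCOC)cc(OCOC)c(C[C@@H](CC=C)[C@@H](C)CO[Si](C)(C)C(C)(C)C)c2O1 | intermediate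
30 | tert-butyl {4-[(2S)-8-[(2R,3R)-4-[(tert-butyldimethylsilyl)oxy]-3-methyl-2-(3-methylbut-2-en-1-yl)butyl]-5,7-bis(methoxymethoxy)-4-oxo-3,4-dihydro-2H-chromen-2-yl]-3-methoxyphenyl} carbonate | COc1cc(OC(=O)OC(C)(C)C)ccc1[C@@H]1CC(=O)c2c(OCOC)cc(OCOC)c(C[C@@H](CC=C(C)C)[C@@H](C)CO[Si](C)(C)C(C)(C)C)c2O1 | intermediate
31 | (2S)-5,7-dihydroxy-2-(4-hydroxy-2-methoxyphenyl)-8-[(2R,3R)-4-hydroxy-3-methyl-2-(3-methylbut-2-en-1-yl)butyl]-2,3-dihydro-4H-chromen-4-one (CNP0081318.1) | COc1cc(O)ccc1[C@@H]1CC(=O)c2c(O)cc(O)c(C[C@@H](CC=C(C)C)[C@@H](C)CO)c2O1 | target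

**Step count**

Total: 17 steps. Longest linear sequence: 11 steps (steps 1–5, 10–12, 15–17, from 1).

**Steps most likely to fail**

Step 15 (Proposed new method). What may go wrong: the ring oxygen of the lactone may add to the aryne too slowly, so that the aryne is lost to oligomerisation or to the solvent; attack through the carbonyl oxygen, or ionisation of the benzylic C2–O1 bond, would lead to decarboxylation or to loss of configuration at C2. The fallback uses known chemistry, gives up the strained lactone for an open-chain acid, sets out from 23 and 24, and comes back to the route at 31. Aldehyde 24 would be protected (MOMCl, iPr2NEt, CH2Cl2) as 2-methoxy-4-(methoxymethoxy)benzaldehyde F1 and homologated by Knoevenagel–Doebner condensation (malonic acid, pyridine, cat. piperidine, 80 °C) to (E)-3-[2-methoxy-4-(methoxymethoxy)phenyl]prop-2-enoic acid F2. Aryne 28, generated from 23 with CsF in THF at 125 °C (sealed tube) in the presence of F2, should undergo the known C–O insertion of arynes into carboxylic acids (carboxylate to C8a, acyl shift to C4a). The 2'-hydroxychalcone so formed should close by oxa-Michael addition to 8-[(2R,3R)-2-allyl-4-[(tert-butyldimethylsilyl)oxy]-3-methylbutyl]-2-[2-methoxy-4-(methoxymethoxy)phenyl]-5,7-bis(methoxymethoxy)chroman-4-one F3, a mixture of the two C2 epimers. Because the side-chain stereocentres are fixed, these are diastereomers; the (2S) epimer of that chromanone F4 would be isolated by preparative HPLC, and the (2R) epimer re-equilibrated with base through the chalcone and recycled. Cross-metathesis as in step 16 should give the prenyl compound (2S)-8-[(2R,3R)-4-[(tert-butyldimethylsilyl)oxy]-3-methyl-2-(3-methylbut-2-en-1-yl)butyl]-2-[2-methoxy-4-(methoxymethoxy)phenyl]-5,7-bis(methoxymethoxy)chroman-4-one F5, and the acid treatment of step 17 should give 31.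

Step 14. What may go wrong: slow cycloaddition with an electron-rich, ortho-substituted aromatic aldehyde, incomplete enantiocontrol, and decarboxylation or ionisation of the benzylic lactone during isolation. The fallback sets out from 25 and comes back at 27. Roskamp homologation of 25 (benzyl diazoacetate, cat. SnCl2, CH2Cl2) should give benzyl 3-[4-(tert-butoxycarbonyloxy)-2-methoxyphenyl]-3-oxopropanoate F6. Noyori asymmetric transfer hydrogenation (RuCl[(S,S)-TsDPEN](p-cymene), HCO2H/Et3N), whose sense of induction for aryl ketones is well established, should give benzyl (3S)-3-[4-(tert-butoxycarbonyloxy)-2-methoxyphenyl]-3-hydroxypropanoate F7. Hydrogenolysis (H2, Pd/C, EtOAc) should give (3S)-3-[4-(tert-butoxycarbonyloxy)-2-methoxyphenyl]-3-hydroxypropanoic acid F8, which would be lactonised with retention by carboxyl activation (PhSO2Cl, pyridine, 0 °C) to 27.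

Step 17. What may go wrong: Markovnikov addition of HCl or methanol to the trisubstituted prenyl olefin during the acid treatment, and slow loss of configuration at C2 if heating has to be prolonged. The fallback reverses the order of the last two operations, sets out from 29 and comes back at 31. The same acid treatment applied to 29, whose terminal olefin is inert to dilute acid, should give (2S)-8-[(2R,3R)-2-allyl-4-hydroxy-3-methylbutyl]-5,7-dihydroxy-2-(4-hydroxy-2-methoxyphenyl)-2,3-dihydro-4H-chromen-4-one F9. Cross-metathesis of this tetraol with 2-methylbut-2-ene (Hoveyda–Grubbs II, CH2Cl2, 40 °C), which tolerates free phenols and alcohols, would then deliver 31 as the last step.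

**Further compounds**

F1 | step 15 | 2-methoxy-4-(methoxymethoxy)benzaldehyde | COCOc1ccc(C=O)c(OC)c1
F2 | step 15 | (E)-3-[2-methoxy-4-(methoxymethoxy)phenyl]prop-2-enoic acid | COCOc1ccc(/C=C/C(O)=O)c(OC)c1
F3 | step 15 | 8-[(2R,3R)-2-allyl-4-[(tert-butyldimethylsilyl)oxy]-3-methylbutyl]-2-[2-methoxy-4-(methoxymethoxy)phenyl]-5,7-bis(methoxymethoxy)chroman-4-one (mixture of C2 epimers) | COCOc1ccc(C2CC(=O)c3c(OCOC)cc(OCOC)c(C[C@@H](CC=C)[C@@H](C)CO[Si](C)(C)C(C)(C)C)c3O2)c(OC)c1
F4 | step 15 | (2S)-8-[(2R,3R)-2-allyl-4-[(tert-butyldimethylsilyl)oxy]-3-methylbutyl]-2-[2-methoxy-4-(methoxymethoxy)phenyl]-5,7-bis(methoxymethoxy)chroman-4-one | COCOc1ccc([C@@H]2CC(=O)c3c(OCOC)cc(OCOC)c(C[C@@H](CC=C)[C@@H](C)CO[Si](C)(C)C(C)(C)C)c3O2)c(OC)c1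
F5 | step 15 | (2S)-8-[(2R,3R)-4-[(tert-butyldimethylsilyl)oxy]-3-methyl-2-(3-methylbut-2-en-1-yl)butyl]-2-[2-methoxy-4-(methoxymethoxy)phenyl]-5,7-bis(methoxymethoxy)chroman-4-one | COCOc1ccc([C@@H]2CC(=O)c3c(OCOC)cc(OCOC)c(C[C@@H](CC=C(C)C)[C@@H](C)CO[Si](C)(C)C(C)(C)C)c3O2)c(OC)c1
F6 | step 14 | benzyl 3-[4-(tert-butoxycarbonyloxy)-2-methoxyphenyl]-3-oxopropanoate | COc1cc(OC(=O)OC(C)(C)C)ccc1C(=O)CC(=O)OCc1ccccc1
F7 | step 14 | benzyl (3S)-3-[4-(tert-butoxycarbonyloxy)-2-methoxyphenyl]-3-hydroxypropanoate | COc1cc(OC(=O)OC(C)(C)C)ccc1[C@@H](O)CC(=O)OCc1ccccc1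
F8 | step 14 | (3S)-3-[4-(tert-butoxycarbonyloxy)-2-methoxyphenyl]-3-hydroxypropanoic acid | COc1cc(OC(=O)OC(C)(C)C)ccc1[C@@H](O)CC(O)=O
F9 | step 17 | (2S)-8-[(2R,3R)-2-allyl-4-hydroxy-3-methylbutyl]-5,7-dihydroxy-2-(4-hydroxy-2-methoxyphenyl)-2,3-dihydro-4H-chromen-4-one | COc1cc(O)ccc1[C@@H]1CC(=O)c2c(O)cc(O)c(C[C@@H](CC=C)[C@@H](C)CO)c2O1
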